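**Retrosynthetic overview**
- Feature: in ring C the carbonyl carbon C4 sits on ring A ortho to the ring oxygen O1, so C4 can be the formyl carbon of a salicylaldehyde, while C3 and C2 with ring B can come from the carbene carbon and the aroyl group of a sulfoxonium ylide.
- Precursors: 2,4,6-trihydroxybenzaldehyde 1 is dibenzylated to aldehyde 2; acid 3 is taken through chloride 4 and, with trimethylsulfoxonium iodide 5 (as methylide 6), to ylide 7.
- Key disconnection: C4–C3 and O1–C2 of ring C; 2 and 7 couple under [Cp*RhCl2]2 (trivalent rhodium) to diketone 8, which cyclodehydrates to tetrabenzyl flavone 9.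
- End game: 9 is debenzylated to luteolin 10, the ring B catechol is masked as ketal 11, the 7-hydroxyl is sulfated (salts 12, 13), and the ketal is removed (salt 14) to give target 15.
- Ring order: rings A and B are bought; ring C is the only ring formed (step 4).

Key step: step 4

Assumption: the target is taken as the free hydrogen sulfate drawn; because aryl hydrogen sulfates hydrolyse in their own acidity, the sulfate is carried as its sodium salt and protonated only in the last operation, cold.

**Step 1**
Reactants: 1 2,4,6-trihydroxybenzaldehyde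
Product: 2 4,6-bis(benzyloxy)-2-hydroxybenzaldehyde
Conditions: BnBr (2.05 equiv), K2CO3 (2.2 equiv), DMF, 0 °C to rt
Reagents that add atoms: benzyl bromide, BrCc1ccccc1
Why: Williamson etherification should take the non-chelated, most acidic 4-hydroxyl first and then one of the two equivalent ortho hydroxyls, after which the last hydroxyl is held in a hydrogen bond to the formyl oxygen and is left free.

**Step 2**
Reactants: 3 3,4-bis(benzyloxy)benzoic acid
Product: 4 3,4-bis(benzyloxy)benzoyl chloride
Conditions: (COCl)2 (1.3 equiv), DMF (cat.), CH2Cl2, 0 °C to rt; evaporate, use crude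
Reagents that add atoms: oxalyl chloride, O=C(Cl)C(=O)Cl
Why: acid chloride formation through the catalytic chloroiminium (Vilsmeier-type) species is standard and leaves aryl benzyl ethers untouched.

**Step 3**
Reactants: 4 3,4-bis(benzyloxy)benzoyl chloride; 5 trimethylsulfoxonium iodide
Product: 7 1-[3,4-bis(benzyloxy)phenyl]-2-[dimethyl(oxo)-lambda6-sulfanylidene]ethanone, via dimethylsulfoxonium methylide 6 (not isolated)
Conditions: 5 (3 equiv), KOtBu (3 equiv), THF, reflux; then 4 in THF, 0 °C to rt
Reagents that add atoms: none
Why: C-acylation of the Corey–Chaykovsky methylide by the acid chloride, followed by deprotonation of the acylsulfoxonium salt by a second equivalent of methylide, is the usual preparation of stabilised beta-keto sulfoxonium ylides.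

**Step 4**
Reactants: 2 4,6-bis(benzyloxy)-2-hydroxybenzaldehyde; 7 1-[3,4-bis(benzyloxy)phenyl]-2-[dimethyl(oxo)-lambda6-sulfanylidene]ethanone
Product: 9 5,7,3',4'-tetrakis(benzyloxy)flavone, via 1,3-diketone 8 (not isolated)
Conditions: [Cp*RhCl2]2 (4 mol %), AgSbF6 (16 mol %), AcOH (2 equiv), ClCH2CH2Cl, 100 °C, N2; 7 (1.5 equiv) added in portions
Reagents that add atoms: none
Why: The phenoxide of 2 binds the cationic Cp*Rh centre (trivalent rhodium) and acetate-assisted cleavage of the formyl C–H bond gives a five-membered acyl rhodacycle; ylide 7 then binds through carbon, loses dimethyl sulfoxide to a rhodium carbene, the acyl group migrates to the carbene carbon to form C4–C3, and acetic acid protonates the Rh–C bond to release diketone 8 and return the catalyst. The closest known reaction is the redox-neutral annulation of salicylaldehydes with aroyl sulfoxonium ylides to flavones under the same catalyst type, applied here to a dibenzyloxy substrate. Ring C closes when the free 2-hydroxyl of 8 adds to the aroyl carbonyl (O1–C2) in a 6-exo-trig mode and the hemiketal loses water under the acidic conditions to give the pyranone. No stereocentre is formed. The step needs cleavage of the aldehyde C–H bond in preference to any aryl C–H bond, which the phenoxide secures because only the formyl hydrogen can be reached through a five-membered metallacycle (its ortho ring hydrogen would require a four-membered one). Self-annulation of the ylide through its own ring B ortho hydrogens is held back by the stronger anionic director on 2 and by portionwise addition of 7.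

**Step 5**
Reactants: 9 5,7,3',4'-tetrakis(benzyloxy)flavone
Product: 10 luteolin (5,7,3',4'-tetrahydroxyflavone)
Conditions: H2 (1 atm), 10% Pd/C, THF–MeOH, rt to 40 °C
Reagents that add atoms: none
Why: catalytic hydrogenolysis should cleave the four aryl benzyl ethers, while the C2=C3 bond, being part of the aromatic pyranone, is not reduced under these mild conditions.

**Step 6**
Reactants: 10 luteolin
Product: 11 3',4'-O-(diphenylmethylene)luteolin [2-(2,2-diphenyl-1,3-benzodioxol-5-yl)-5,7-dihydroxy-4H-chromen-4-one]
Conditions: Ph2CCl2 (1.5 equiv), Ph2O, 175 °C, 30 min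
Reagents that add atoms: dichlorodiphenylmethane, ClC(Cl)(c1ccccc1)c1ccccc1
Why: thermal double O-alkylation (ketalisation) by the benzhydrylic dichloride can form a stable five-membered 1,3-benzodioxole only at the vicinal 3',4'-diol, which is the established catechol-selective protection of polyhydroxyflavones.

**Step 7**
Reactants: 11 3',4'-O-(diphenylmethylene)luteolin
Product: 13 sodium 2-(2,2-diphenyl-1,3-benzodioxol-5-yl)-5-hydroxy-4-oxo-4H-chromen-7-yl sulfate, via pyridinium 7-sulfate 12 (not isolated)
Conditions: SO3·pyridine (3 equiv), pyridine, rt; then aq NaHCO3 to pH 7–8; C18 reverse-phase chromatography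
Reagents that add atoms: sulfur trioxide pyridine complex, O=S(=O)([O-])[n+]1ccccc1; sodium hydrogen carbonate, [Na+].OC([O-])=O
Why: O-sulfation with the SO3–amine complex should occur at the acidic, unhindered 7-hydroxyl because the 5-hydroxyl is tied up in its hydrogen bond to the C4 carbonyl and the catechol is masked; exchange to the sodium salt removes pyridine, which would slow the following hydrogenolysis.

**Step 8**
Reactants: 13 sodium 2-(2,2-diphenyl-1,3-benzodioxol-5-yl)-5-hydroxy-4-oxo-4H-chromen-7-yl sulfate
Product: 15 luteolin 7-sulfate (free hydrogen sulfate), via sodium luteolin 7-sulfate 14 (not isolated)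
Conditions: H2 (1 atm), 10% Pd/C, THF–MeOH–H2O, rt; filter; then aq HCl (1.0 equiv), 0 °C; C18 desalting (H2O, then MeOH–H2O); lyophilise
Reagents that add atoms: none
Why: hydrogenolysis of the two doubly benzylic C–O bonds of the diphenylmethylene ketal should free the catechol while the sulfate monoester salt is inert to H2 over palladium, and cold stoichiometric protonation then gives the hydrogen sulfate without prolonged exposure to acid.

**Compound list**
1 | 2,4,6-trihydroxybenzaldehyde | O=Cc1c(O)cc(O)cc1O | starting material
2 | 4,6-bis(benzyloxy)-2-hydroxybenzaldehyde | O=Cc1c(O)cc(OCc2ccccc2)cc1OCc1ccccc1 | intermediate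
3 | 3,4-bis(benzyloxy)benzoic acid | O=C(O)c1ccc(OCc2ccccc2)c(OCc2ccccc2)c1 | starting material
4 | 3,4-bis(benzyloxy)benzoyl chloride | O=C(Cl)c1ccc(OCc2ccccc2)c(OCc2ccccc2)c1 | intermediate
5 | trimethylsulfoxonium iodide | C[S+](C)(C)=O.[I-] | starting material
6 | dimethylsulfoxonium methylide | C=S(C)(C)=O | intermediate
7 | 1-[3,4-bis(benzyloxy)phenyl]-2-[dimethyl(oxo)-lambda6-sulfanylidene]ethanone | CS(C)(=O)=CC(=O)c1ccc(OCc2ccccc2)c(OCc2ccccc2)c1 | intermediate
8 | 1-[2,4-bis(benzyloxy)-6-hydroxyphenyl]-3-[3,4-bis(benzyloxy)phenyl]propane-1,3-dione | O=C(CC(=O)c1ccc(OCc2ccccc2)c(OCc2ccccc2)c1)c1c(O)cc(OCc2ccccc2)cc1OCc1ccccc1 | intermediate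
9 | 5,7,3',4'-tetrakis(benzyloxy)flavone | O=c1cc(-c2ccc(OCc3ccccc3)c(OCc3ccccc3)c2)oc2cc(OCc3ccccc3)cc(OCc3ccccc3)c12 | intermediate
10 | luteolin | O=c1cc(-c2ccc(O)c(O)c2)oc2cc(O)cc(O)c12 | intermediate
11 | 3',4'-O-(diphenylmethylene)luteolin | O=c1cc(-c2ccc3c(c2)OC(c2ccccc2)(c2ccccc2)O3)oc2cc(O)cc(O)c12 | intermediate
12 | pyridinium 2-(2,2-diphenyl-1,3-benzodioxol-5-yl)-5-hydroxy-4-oxo-4H-chromen-7-yl sulfate | O=c1cc(-c2ccc3c(c2)OC(c2ccccc2)(c2ccccc2)O3)oc2cc(OS(=O)(=O)[O-])cc(O)c12.c1cc[nH+]cc1 | intermediate
13 | sodium 2-(2,2-diphenyl-1,3-benzodioxol-5-yl)-5-hydroxy-4-oxo-4H-chromen-7-yl sulfate | O=c1cc(-c2ccc3c(c2)OC(c2ccccc2)(c2ccccc2)O3)oc2cc(OS(=O)(=O)[O-])cc(O)c12.[Na+] | intermediate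
14 | sodium luteolin 7-sulfate | O=c1cc(-c2ccc(O)c(O)c2)oc2cc(OS(=O)(=O)[O-])cc(O)c12.[Na+] | intermediate
15 | luteolin 7-sulfate | O=c1cc(-c2ccc(O)c(O)c2)oc2cc(OS(=O)(=O)O)cc(O)c12 | target

**Step count**
Total: 8 steps. Longest linear sequence: 7 steps (3 to 15 through steps 2, 3, 4, 5, 6, 7, 8).

**Steps most likely to fail**

Step 4. Catalyst turnover may stall on the hindered, very electron-rich aldehyde while the ylide is consumed by self-annulation through ortho C–H activation of its own aryl ring or by O–H insertion of the carbene into the phenol. The fallback is a metal-free Baker–Venkataraman-type acylation that sets out from acid chloride 4 and comes back at flavone 9. Commercial 2,4,6-trihydroxyacetophenone would be dibenzylated as in step 1 to 1-[2,4-bis(benzyloxy)-6-hydroxyphenyl]ethanone F1. Its dilithium phenoxide-enolate (LiN(SiMe3)2, 3 equiv, THF, −78 °C) would be C-acylated by 4 to give the same diketone 8, and TsOH in toluene at 80 °C would cyclodehydrate 8 to 9. Any loss of the 5-O-benzyl group there is harmless, since step 5 removes all benzyl groups.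

Step 1. The partial alkylation may lose chemoselectivity, running on to the chelated hydroxyl or stopping short, so that mono-, di- and tribenzyl ethers form together. The fallback sets out from 1 and comes back at 2. Exhaustive benzylation (BnBr in excess, K2CO3, DMF, 60 °C) would give 2,4,6-tris(benzyloxy)benzaldehyde F2. MgBr2·OEt2 (toluene–Et2O, 80 °C) would then remove a single benzyl group ortho to the formyl group under chelation control, and the resulting magnesium phenoxide chelate resists a second cleavage.

Step 8. Hydrogenolysis of the diaryl ketal may be slow on the polar sulfate salt, and the sulfate monoester may be lost by acid-promoted hydrolysis during the salt-to-acid exchange. The fallback uses a masked sulfate; it sets out from ketal 11 and comes back at target 15, replacing steps 7 and 8. 2,2,2-Trichloroethyl chlorosulfate (Et3N, DMAP, THF, 0 °C to rt) would give the neutral, chromatographable 2-(2,2-diphenyl-1,3-benzodioxol-5-yl)-5-hydroxy-4-oxo-4H-chromen-7-yl 2,2,2-trichloroethyl sulfate F3. The sulfate diester tolerates aqueous acid, so the ketal would be hydrolysed (80% aq AcOH, 80 °C) to 2-(3,4-dihydroxyphenyl)-5-hydroxy-4-oxo-4H-chromen-7-yl 2,2,2-trichloroethyl sulfate F4. Zinc dust and HCO2NH4 in MeOH at rt would cleave the trichloroethyl group reductively to ammonium luteolin 7-sulfate F5, and cold aq HCl (1.0 equiv) with C18 desalting would give 15.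

**Further compounds**
F1 | step 4 | 1-[2,4-bis(benzyloxy)-6-hydroxyphenyl]ethanone | CC(=O)c1c(O)cc(OCc2ccccc2)cc1OCc1ccccc1
F2 | step 1 | 2,4,6-tris(benzyloxy)benzaldehyde | O=Cc1c(OCc2ccccc2)cc(OCc2ccccc2)cc1OCc1ccccc1
F3 | step 8 | 2-(2,2-diphenyl-1,3-benzodioxol-5-yl)-5-hydroxy-4-oxo-4H-chromen-7-yl 2,2,2-trichloroethyl sulfate | O=c1cc(-c2ccc3c(c2)OC(c2ccccc2)(c2ccccc2)O3)oc2cc(OS(=O)(=O)OCC(Cl)(Cl)Cl)cc(O)c12
F4 | step 8 | 2-(3,4-dihydroxyphenyl)-5-hydroxy-4-oxo-4H-chromen-7-yl 2,2,2-trichloroethyl sulfate | O=c1cc(-c2ccc(O)c(O)c2)oc2cc(OS(=O)(=O)OCC(Cl)(Cl)Cl)cc(O)c12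
F5 | step 8 | ammonium luteolin 7-sulfate | O=c1cc(-c2ccc(O)c(O)c2)oc2cc(OS(=O)(=O)[O-])cc(O)c12.[NH4+]
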